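Of anything lost at a rate proportional to its own amount, equal times take equal shares, so the logarithm of charged over left adds up with time, while the percent made does not. The next run has to be settled with it: in 30 min, will 33.6 mM of nucleophile, the limiting reagent against 42 mM of electrophile, bring the electrophile left below what has reacted, or must the charge be raised first?

in all of them: electrophile 42 mM

| run | nucleophile | buffer base | buffer acid | remark | time |
|---|---|---|---|---|---|
| ochre | 47 mM | 84 mM | 4.2 mM | run made earlier |  |
| green | 74 mM | 84 mM | 4.2 mM | run made earlier |  |
| flask | 33.6 mM | 84.0 mM | 4.20 mM |  | 30 min |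

| run | time / min | electrophile / % | target / % |
|---|---|---|---|
| ochre | 2.50 | 88.6 | 10.1 |
| ochre | 4.00 | 83.0 | 15.8 |
| ochre | 6.00 | 75.7 | 22.0 |
| ochre | 8.00 | 69.9 | 26.8 |
| ochre | 12.0 | 60.3 | 35.7 |
| ochre | 20.0 | 46.3 | 48.0 |
| ochre | 30.0 | 35.0 | 57.9 |
| green | 1.50 | 89.1 | 10.1 |
| green | 5.00 | 69.9 | 28.2 |
| green | 8.00 | 58.4 | 39.9 |
| green | 12.0 | 45.7 | 51.0 |
| green | 20.0 | 29.7 | 65.1 |
| green | 25.0 | 23.8 | 71.5 |
| green | 30.0 | 18.9 | 75.9 |

(standard deviation of a reading: 0.3 percentage points)

1. part of the electrophile that has reacted at 30 min
2. pH of the solution at 30 min

- the analysis behind the earlier runs scatters by 0.3 percentage points, standard deviation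
- what has gone from electrophile into another species counts as reacted, even if it can come back
- a reading or a percentage of target counts all its forms, free or not
- the earlier runs do not show the pH; that part of a forecast is a guess

Between the ochre and green runs, the [nucleophile] charged changes while the electrophile, buffer base, buffer acid and time stay the same. At 30.0 min the ochre run leaves 35.0 % of its electrophile, which gives 0.0223 mM⁻¹ per unit of [nucleophile] charged. The green run leaves 18.9 %, which gives 0.0225 mM⁻¹. Their mean, 0.0224 mM⁻¹, is the loss per nucleophile: the logarithm of electrophile charged over electrophile left at that time, divided by the [nucleophile] charged. But [nucleophile] falls along each run, so this constancy is only a reading from two runs, and the nucleophile charged to the flask lies below that of both.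

Multiplied by 33.6 mM, the loss per nucleophile gives a logarithm of 0.753. The reckoning here therefore expects the flask to leave 47.1 % and to have 52.9 % reacted, more than it leaves, so the charge can stand.

The forecast, built on a second-order rate and “a slow side path”, gives 52 % (48 % to 56 %), which is 0.90 percentage points below this reckoning. For the pH it gives 7 (4.5 to 9.5) and calls that a guess.

The flask gives 53.4 % reacted and pH 9.05, from this scheme:

    electrophile + nucleophile → acid + target + leaving group (k = 0.0165 M⁻¹ s⁻¹)
    protonated nucleophile ⇌ nucleophile + acid, settled at all times (K = 7.90 × 10⁻⁷ M)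
    buffer acid ⇌ buffer base + acid, settled at all times (K = 2.50 × 10⁻⁹ M)
    crystals ⇌ target, rate k4*(cs4 - [target]) while solid is left; crystals form when [target] > cs4 (solubility = 15.0 mM, k = 0.0193 s⁻¹)
    electrophile ⇌ dormant form (K = 1.21, k = 7.19 × 10⁻⁵ s⁻¹)

The loss per nucleophile of the flask itself comes to 0.0227 mM⁻¹, against 0.0224 mM⁻¹ from the runs. The neighbouring flask is the same but for 84 mM of nucleophile. The value from the runs gives it a logarithm of 1.88, hence 15.2 % of its electrophile left. At 30.0 min that neighbour holds 15 % of its electrophile, with 85.3 % reacted.

The earlier runs and the new flask are calculated for an exercise; scatter was added.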